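**Retrosynthetic overview**

1. Target 17 ⇐ (−)-spectaline 16 (O-acetylation with the amine protonated) ⇐ ketal 15 ⇐ bridged N,O-ketal 13 (hydrogenolysis of N-benzyl and reduction at C6 give the all-cis ring).
2. Key disconnection: the bond between the carbinol carbon C3 and the ring CH2 C4, made by a photoredox strain-release cyclisation of aldehyde 12. The same operation closes the piperidine ring and a temporary oxygen bridge from the C3 oxygen to C6 (a 7-oxa-2-azabicyclo[2.2.1]heptane).
3. Enabling feature: the cyclopropane bonded to nitrogen in 12. Its quaternary carbon carries the nitrogen and the C12 chain and becomes C6 (as an iminium); its two CH2 groups become C5 and the radical carbon C4; the aldehyde carbon on the alanine-derived arm of the same nitrogen becomes C3.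
4. 12 ⇐ 1-alkylcyclopropylamine 6 (Kulinkovich–Szymoniak reaction of nitrile 4; EtMgBr supplies C4 and C5) + ethyl (S)-lactate triflate (SN2 with inversion gives the D-alanine centre C2, the only source of chirality), then N-benzylation, reduction and Swern oxidation.
5. Nitrile 4 ⇐ copper-catalysed coupling of the Grignard reagent of bromo ketal 1 with bromonitrile 2. Ring order: cyclopropane (step 2), piperidine plus oxygen bridge (step 7), bridge opened (step 8).

Key step: step 7

Assumption: 2-(2-bromoethyl)-2-methyl-1,3-dioxolane, 11-bromoundecanenitrile and ethyl (S)-lactate are taken as purchasable, and the chain ketone is carried as its ethylene ketal from step 1 to step 9.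

**Route**

Step 1
Reactants: 1 2-(2-bromoethyl)-2-methyl-1,3-dioxolane; 2 11-bromoundecanenitrile
Product: 4 13-(2-methyl-1,3-dioxolan-2-yl)tridecanenitrile, via Grignard reagent 3 (not isolated)
Conditions: 1, Mg, THF, 25 °C; then 2, Li2CuCl4 (3 mol %), NMP, THF, 0 °C to rt
Reagents that add atoms: none
Why: Copper-catalysed Kumada-type sp3–sp3 coupling of a primary alkyl Grignard reagent with a primary alkyl bromide is fast at 0 °C, so the nitrile and the ketal should be left untouched; no stereocentre is formed.

Step 2
Reactants: 4 13-(2-methyl-1,3-dioxolan-2-yl)tridecanenitrile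
Product: 6 1-[12-(2-methyl-1,3-dioxolan-2-yl)dodecyl]cyclopropan-1-amine, via azatitanacyclopentene 5 (not isolated)
Conditions: EtMgBr (2.2 equiv), Ti(OiPr)4 (1.1 equiv), Et2O, −78 °C to rt; BF3·OEt2 (2 equiv), rt; aq. NaOH work-up
Reagents that add atoms: ethylmagnesium bromide, CC[Mg]Br
Why: Kulinkovich–Szymoniak cyclopropanation, in which EtMgBr and Ti(OiPr)4 deliver a C2H4 unit to the nitrile carbon to give 5 and BF3·OEt2 contracts 5 to the primary 1-alkylcyclopropylamine, an unhindered primary-alkyl nitrile being a favourable substrate and the basic work-up sparing the ketal; no stereocentre is formed.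

Step 3
Reactants: 6 1-[12-(2-methyl-1,3-dioxolan-2-yl)dodecyl]cyclopropan-1-amine; 7 ethyl (S)-lactate
Product: 9 ethyl (2R)-2-({1-[12-(2-methyl-1,3-dioxolan-2-yl)dodecyl]cyclopropyl}amino)propanoate, via lactate triflate 8 (not isolated)
Conditions: 7, Tf2O (1.0 equiv), 2,6-lutidine, CH2Cl2, −78 °C; then 6, iPr2NEt, −78 °C to rt
Reagents that add atoms: none
Why: SN2 displacement of the α-triflyloxy ester by the primary amine proceeds with inversion, so the (S)-lactate centre becomes the (R) centre of the D-alanine unit (the future C2), and the hindered secondary amine formed should not be alkylated a second time.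

Step 4
Reactants: 9 ethyl (2R)-2-({1-[12-(2-methyl-1,3-dioxolan-2-yl)dodecyl]cyclopropyl}amino)propanoate
Product: 10 ethyl (2R)-2-(benzyl{1-[12-(2-methyl-1,3-dioxolan-2-yl)dodecyl]cyclopropyl}amino)propanoate
Conditions: BnBr, K2CO3, KI (cat.), MeCN, 70 °C
Reagents that add atoms: benzyl bromide, BrCc1ccccc1
Why: N-Benzylation (SN2 on benzyl bromide) gives a tertiary amine that tolerates the later aldehyde, is easily oxidised in the key step and is removable by hydrogenolysis; the stereocentre is not touched.

Step 5
Reactants: 10 ethyl (2R)-2-(benzyl{1-[12-(2-methyl-1,3-dioxolan-2-yl)dodecyl]cyclopropyl}amino)propanoate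
Product: 11 (2R)-2-(benzyl{1-[12-(2-methyl-1,3-dioxolan-2-yl)dodecyl]cyclopropyl}amino)propan-1-ol
Conditions: LiAlH4, THF, 0 °C
Reagents that add atoms: none
Why: Hydride reduction of the ester to the primary alcohol, to which the ketal, the cyclopropane, the benzylamine and the stereocentre are inert.

Step 6
Reactants: 11 (2R)-2-(benzyl{1-[12-(2-methyl-1,3-dioxolan-2-yl)dodecyl]cyclopropyl}amino)propan-1-ol
Product: 12 (2R)-2-(benzyl{1-[12-(2-methyl-1,3-dioxolan-2-yl)dodecyl]cyclopropyl}amino)propanal
Conditions: (COCl)2, DMSO, CH2Cl2, −78 °C; Et3N, −78 to −20 °C; used crude at once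
Reagents that add atoms: none
Why: Swern oxidation gives the N,N-dialkyl α-amino aldehyde, a class that keeps its configuration when it is not chromatographed and is used immediately, and the tertiary amine is not oxidised under these conditions.

Step 7
Reactants: 12 (2R)-2-(benzyl{1-[12-(2-methyl-1,3-dioxolan-2-yl)dodecyl]cyclopropyl}amino)propanal
Product: 13 (1S,3R,4R)-2-benzyl-3-methyl-1-[12-(2-methyl-1,3-dioxolan-2-yl)dodecyl]-7-oxa-2-azabicyclo[2.2.1]heptane
Conditions: 4CzIPN (2,4,5,6-tetrakis(carbazol-9-yl)isophthalonitrile, 2 mol %), degassed MeCN (0.02 M), 456 nm LEDs, rt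
Reagents that add atoms: none
Why: Proposed new method: the excited photocatalyst oxidises the trialkylamine of 12 to its aminium radical cation, the cyclopropane bond next to nitrogen breaks with release of ring strain to give a distonic ion (N-benzyl ketiminium at the former quaternary carbon, primary radical on the former ring CH2), and this radical adds to the aldehyde carbon to make the new C–C bond, after which the alkoxy radical closes onto the iminium carbon (or is first reduced by the photocatalyst radical anion and then adds as alkoxide) and the electron is returned, so that the step is a redox-neutral isomerisation. The closest known reaction type is the photoredox formal (3+2) cycloaddition of N,N-dialkylaminocyclopropanes with alkenes, together with the known 6-exo cyclisation of alkyl radicals onto aldehydes, and what is new is the use of a tethered C=O π bond as the two-atom partner. The piperidine ring closes by 6-exo-trig radical attack on the carbonyl carbon and the oxygen bridge by 5-exo-trig attack of oxygen on the iminium carbon. The new carbinol centre (4R in 13) is controlled by the alanine-derived centre, since in the compact bicyclic transition state the methyl group sits exo, on the side of the one-atom oxygen bridge, and not endo over the two-carbon bridge, and since the C=O addition is reversible (β-scission of the alkoxy radical) the material should drain through this less strained exo-methyl ketal, which is the 2,3-cis series of the target; the bridgehead aminal centre (1S) then follows from geometry because the oxygen can only bridge on its own face. The step needs the radical chain cis to the aldehyde-bearing nitrogen substituent on the iminium, which reversible 3-exo reclosure of the distonic ion allows by interconverting the two iminium geometries, and it needs oxidation of the amine only, which is secured because the trialkylamine is by far the most easily oxidised group in 12. Dilute, degassed conditions are chosen so that hydrogen abstraction and oxygen trapping do not compete with the two ring closures.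

Step 8
Reactants: 13 (1S,3R,4R)-2-benzyl-3-methyl-1-[12-(2-methyl-1,3-dioxolan-2-yl)dodecyl]-7-oxa-2-azabicyclo[2.2.1]heptane
Product: 15 (2R,3R,6S)-2-methyl-6-[12-(2-methyl-1,3-dioxolan-2-yl)dodecyl]piperidin-3-ol, via cyclic imine 14 (not isolated)
Conditions: H2 (3 atm), Pd(OH)2/C, EtOH, rt
Reagents that add atoms: none
Why: In neutral ethanol the ketal should not ionise, so hydrogenolysis of the N-benzyl group should come first and release cyclic imine 14 (the ring-chain tautomer of the N-unsubstituted ketal), and catalytic hydrogenation of such a 2,6-disubstituted cyclic imine should place the new hydrogen axial and the chain equatorial, cis to the equatorial methyl group, which sets the last stereocentre (6S) and gives the all-cis ring.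

Step 9
Reactants: 15 (2R,3R,6S)-2-methyl-6-[12-(2-methyl-1,3-dioxolan-2-yl)dodecyl]piperidin-3-ol
Product: 16 (−)-spectaline, 14-[(2S,5R,6R)-5-hydroxy-6-methylpiperidin-2-yl]tetradecan-2-one
Conditions: 1 M aq. HCl, THF, rt; then aq. NaOH
Reagents that add atoms: water, O
Why: Acid hydrolysis of the dioxolane releases the methyl ketone while the amine is protected as its ammonium salt, and basification gives the free amino alcohol with no stereocentre affected.

Step 10
Reactants: 16 (−)-spectaline, 14-[(2S,5R,6R)-5-hydroxy-6-methylpiperidin-2-yl]tetradecan-2-one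
Product: 17 (−)-3-O-acetylspectaline, (2R,3R,6S)-2-methyl-6-(13-oxotetradecyl)piperidin-3-yl acetate
Conditions: AcCl, CF3CO2H, 0 °C to rt; then cold aq. NaHCO3
Reagents that add atoms: acetyl chloride, CC(Cl)=O
Why: Chemoselective O-acylation under strongly acidic conditions, in which the amine is fully protonated in CF3CO2H and cannot be acylated, so acetyl chloride should acylate only the secondary alcohol with retention at the carbinol carbon, and cold neutralisation then frees the hindered amine.

**Compound list**

1 | 2-(2-bromoethyl)-2-methyl-1,3-dioxolane | CC1(CCBr)OCCO1 | starting material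
2 | 11-bromoundecanenitrile | N#CCCCCCCCCCCBr | starting material
3 | [2-(2-methyl-1,3-dioxolan-2-yl)ethyl]magnesium bromide (formed in situ) | CC1(CC[Mg]Br)OCCO1 | intermediate
4 | 13-(2-methyl-1,3-dioxolan-2-yl)tridecanenitrile | CC1(CCCCCCCCCCCCC#N)OCCO1 | intermediate
5 | 5-[12-(2-methyl-1,3-dioxolan-2-yl)dodecyl]-2,2-di(propan-2-yloxy)-1-aza-2-titanacyclopent-1(5)-ene (azatitanacyclopentene, formed in situ) | CC1(CCCCCCCCCCCCC2=N[Ti](OC(C)C)(OC(C)C)CC2)OCCO1 | intermediate
6 | 1-[12-(2-methyl-1,3-dioxolan-2-yl)dodecyl]cyclopropan-1-amine | CC1(CCCCCCCCCCCCC2(N)CC2)OCCO1 | intermediate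
7 | ethyl (S)-lactate, ethyl (2S)-2-hydroxypropanoate | C[C@H](O)C(=O)OCC | starting material
8 | ethyl (2S)-2-[(trifluoromethanesulfonyl)oxy]propanoate (formed in situ) | C[C@H](OS(=O)(=O)C(F)(F)F)C(=O)OCC | intermediate
9 | ethyl (2R)-2-({1-[12-(2-methyl-1,3-dioxolan-2-yl)dodecyl]cyclopropyl}amino)propanoate | C[C@@H](NC1(CCCCCCCCCCCCC2(C)OCCO2)CC1)C(=O)OCC | intermediate
10 | ethyl (2R)-2-(benzyl{1-[12-(2-methyl-1,3-dioxolan-2-yl)dodecyl]cyclopropyl}amino)propanoate | C[C@@H](N(Cc1ccccc1)C2(CCCCCCCCCCCCC3(C)OCCO3)CC2)C(=O)OCC | intermediate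
11 | (2R)-2-(benzyl{1-[12-(2-methyl-1,3-dioxolan-2-yl)dodecyl]cyclopropyl}amino)propan-1-ol | C[C@@H](N(Cc1ccccc1)C2(CCCCCCCCCCCCC3(C)OCCO3)CC2)CO | intermediate
12 | (2R)-2-(benzyl{1-[12-(2-methyl-1,3-dioxolan-2-yl)dodecyl]cyclopropyl}amino)propanal | C[C@@H](N(Cc1ccccc1)C2(CCCCCCCCCCCCC3(C)OCCO3)CC2)C=O | intermediate
13 | (1S,3R,4R)-2-benzyl-3-methyl-1-[12-(2-methyl-1,3-dioxolan-2-yl)dodecyl]-7-oxa-2-azabicyclo[2.2.1]heptane (methyl exo, syn to the oxygen bridge) | CC1(CCCCCCCCCCCC[C@]23CC[C@@H](O3)[C@@H](C)N2Cc4ccccc4)OCCO1 | intermediate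
14 | (2R,3R)-2-methyl-6-[12-(2-methyl-1,3-dioxolan-2-yl)dodecyl]-2,3,4,5-tetrahydropyridin-3-ol (formed in situ) | CC1(CCCCCCCCCCCCC2=N[C@H](C)[C@H](O)CC2)OCCO1 | intermediate
15 | (2R,3R,6S)-2-methyl-6-[12-(2-methyl-1,3-dioxolan-2-yl)dodecyl]piperidin-3-ol (all-cis) | CC1(CCCCCCCCCCCC[C@H]2CC[C@@H](O)[C@@H](C)N2)OCCO1 | intermediate
16 | (−)-spectaline, 14-[(2S,5R,6R)-5-hydroxy-6-methylpiperidin-2-yl]tetradecan-2-one | CC(=O)CCCCCCCCCCCC[C@H]1CC[C@@H](O)[C@@H](C)N1 | intermediate
17 | (−)-3-O-acetylspectaline, (2R,3R,6S)-2-methyl-6-(13-oxotetradecyl)piperidin-3-yl acetate | CC(=O)CCCCCCCCCCCC[C@H]1CC[C@@H](OC(C)=O)[C@@H](C)N1 | target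

**Step count and risks**

Total step count: 10. Longest linear sequence: 10 steps (from 1 and 2 to 17); ethyl (S)-lactate 7 enters at step 3.

Steps most likely to fail:

1. Step 7 (the step with the new method). The ring-opened radical may be lost to hydrogen abstraction or to reclosure without cyclisation, because addition to the C=O group is reversible. The iminium may open with the radical chain on the wrong side of the C=N bond. Attack on the other face of the aldehyde would erode the 2,3-cis relationship.
 Fallback (known chemistry only), setting out from nitrile 4 and coming back at 15. Nitrile 4 is reduced with DIBAL-H (toluene, −78 °C, buffered work-up) to 13-(2-methyl-1,3-dioxolan-2-yl)tridecanal F1. Vinylmagnesium bromide gives the allylic alcohol 15-(2-methyl-1,3-dioxolan-2-yl)pentadec-1-en-3-ol F2, and Dess–Martin periodinane gives the vinyl ketone 15-(2-methyl-1,3-dioxolan-2-yl)pentadec-1-en-3-one F3. Separately, purchased benzyl N-[(2R)-1-oxopropan-2-yl]carbamate F4 is treated with vinylmagnesium bromide, and the syn adduct benzyl N-[(2R,3R)-3-hydroxypent-4-en-2-yl]carbamate F5 is separated from its anti isomer by chromatography. Cross-metathesis of F3 with F5 (second-generation Hoveyda–Grubbs catalyst, CH2Cl2, 40 °C) should give the E-enone benzyl N-[(2R,3R,4E)-3-hydroxy-18-(2-methyl-1,3-dioxolan-2-yl)-6-oxooctadec-4-en-2-yl]carbamate F6. Hydrogenation of F6 (H2, Pd/C, MeOH) should saturate the alkene, remove the carbamate, close the ring to cyclic imine 14 and reduce it to 15.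

2. Step 8. The N-benzyl iminium may be reduced before the benzyl group is lost, with hydrogen delivered to the other face of the C=N bond (2,6-trans ring), or hydrogenolysis may stall at the hindered nitrogen.
 Fallback, setting out from 13 and coming back at 16. Ketal 13 is first hydrolysed (1 M aq. HCl, THF), which opens the N,O-ketal and the dioxolane and gives the open-chain (18R,19R)-19-(benzylamino)-18-hydroxyicosane-2,15-dione F7 (it may rest as its five-membered lactol). Hydrogenation of F7 in dilute solution (H2, Pd(OH)2/C, MeOH) then removes the benzyl group from the secondary ammonium ion, and the primary amine should condense only with the C15 ketone (six-membered imine). The N-unsubstituted imine is reduced to the all-cis ring, which gives 16 directly.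

3. Step 10. Acetylation may also occur on nitrogen if protonation is incomplete, and the acetyl group may migrate from oxygen to nitrogen during neutralisation.
 Fallback, setting out from 15 and coming back at 17. The amine of 15 is protected with Boc2O (MeOH, 40 °C) to give tert-butyl (2R,3R,6S)-3-hydroxy-2-methyl-6-[12-(2-methyl-1,3-dioxolan-2-yl)dodecyl]piperidine-1-carboxylate F8. The alcohol is acetylated under basic conditions (Ac2O, DMAP, pyridine) to give tert-butyl (2R,3R,6S)-3-acetoxy-2-methyl-6-[12-(2-methyl-1,3-dioxolan-2-yl)dodecyl]piperidine-1-carboxylate F9. CF3CO2H–H2O then removes the carbamate and the dioxolane together, and cold NaHCO3 gives 17.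

Further compounds
F1 | step 7 | 13-(2-methyl-1,3-dioxolan-2-yl)tridecanal | CC1(CCCCCCCCCCCCC=O)OCCO1
F2 | step 7 | 15-(2-methyl-1,3-dioxolan-2-yl)pentadec-1-en-3-ol | CC1(CCCCCCCCCCCCC(O)C=C)OCCO1
F3 | step 7 | 15-(2-methyl-1,3-dioxolan-2-yl)pentadec-1-en-3-one | CC1(CCCCCCCCCCCCC(=O)C=C)OCCO1
F4 | step 7 | benzyl N-[(2R)-1-oxopropan-2-yl]carbamate (purchased) | C[C@@H](NC(=O)OCc1ccccc1)C=O
F5 | step 7 | benzyl N-[(2R,3R)-3-hydroxypent-4-en-2-yl]carbamate | C=C[C@@H](O)[C@@H](C)NC(=O)OCc1ccccc1
F6 | step 7 | benzyl N-[(2R,3R,4E)-3-hydroxy-18-(2-methyl-1,3-dioxolan-2-yl)-6-oxooctadec-4-en-2-yl]carbamate | CC1(CCCCCCCCCCCCC(=O)/C=C/[C@@H](O)[C@@H](C)NC(=O)OCc2ccccc2)OCCO1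
F7 | step 8 | (18R,19R)-19-(benzylamino)-18-hydroxyicosane-2,15-dione | CC(=O)CCCCCCCCCCCCC(=O)CC[C@@H](O)[C@@H](C)NCc1ccccc1
F8 | step 10 | tert-butyl (2R,3R,6S)-3-hydroxy-2-methyl-6-[12-(2-methyl-1,3-dioxolan-2-yl)dodecyl]piperidine-1-carboxylate | CC1(CCCCCCCCCCCC[C@H]2CC[C@@H](O)[C@@H](C)N2C(=O)OC(C)(C)C)OCCO1
F9 | step 10 | tert-butyl (2R,3R,6S)-3-acetoxy-2-methyl-6-[12-(2-methyl-1,3-dioxolan-2-yl)dodecyl]piperidine-1-carboxylate | CC1(CCCCCCCCCCCC[C@H]2CC[C@@H](OC(C)=O)[C@@H](C)N2C(=O)OC(C)(C)C)OCCO1
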